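The C3 ketone and the cis C4–C5 epoxide of the ten-membered carbocycle are read as an oxidised (Z)-allylic alcohol, so the ring is opened at C3–C4 (germacrane numbering). A Nozaki–Hiyama–Kishi reaction joins the C4 (Z)-alkenyl iodide to the C3 aldehyde of a seco compound that already carries the trans-fused C6–C7 α-methylene lactone, the C8 tiglate and the C1 silyl ether. One operation forms the C3–C4 bond, the ring and the C3 carbinol that later steers the epoxidation. The seco aldehyde comes from a zinc allylation of a C8–C10/C1–C3 aldehyde with a 3-(bromomethyl)butenolide, followed by tigloylation with inversion at C8.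

Key step: step 15

Assumption: the Ni/Cr closure is taken to give mainly the 3R carbinol (C3–H turned towards C6, C2 and C7 on the same olefin face); the 3S epimer is also usable (see fallbacks).
Note: locants are germacrane locants (C1 CHOH, C3 C=O, C4/C5 epoxide, C6 lactone CH–O, C8 CH–O-tiglate, C10 CHMe, C11–C13 methylene lactone). C6 is labelled S in 25, R in 27 and S again from 28 on, only because CIP priorities change. Compounds 1, 10 and 15 are taken as commercial.

Step 1
Reactants: 1 3-[(4-methoxybenzyl)oxy]propan-1-ol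
Product: 2 3-[(4-methoxybenzyl)oxy]propanal
Conditions: TEMPO (cat.), PhI(OAc)2, CH2Cl2, rt
Reagents that add atoms: none
Why: Oxoammonium (TEMPO/BAIB) oxidation of a primary alcohol should stop at the aldehyde and is mild enough to avoid β-elimination of the PMB ether.

Step 2
Reactants: 2 3-[(4-methoxybenzyl)oxy]propanal
Product: 4 (3R,4S)-1-[(4-methoxybenzyl)oxy]-4-methylhex-5-en-3-ol, via diisopinocampheylborinate 3 (not isolated)
Conditions: trans-but-2-ene, n-BuLi, KOt-Bu, THF, −78 → −45 °C; (−)-Ipc2BOMe, then BF3·OEt2, −78 °C; 2, −78 °C; NaOH, H2O2, rt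
Reagents that add atoms: trans-but-2-ene (C/C=C/C), transferred as (E)-crotyldiisopinocampheylborane (C/C=C/CB([C@@H]1C[C@@H]2C[C@H]([C@H]1C)C2(C)C)[C@@H]1C[C@@H]2C[C@H]([C@H]1C)C2(C)C)
Why: Brown crotylation: the E-crotylborane reacts through a chair transition state, which sets C10-methyl and C1-hydroxyl anti, and the isopinocampheyl groups from (+)-α-pinene direct attack to the Si face of the aldehyde, which should give C1 R and C10 S.

Step 3
Reactants: 4 (3R,4S)-1-[(4-methoxybenzyl)oxy]-4-methylhex-5-en-3-ol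
Product: 5 tert-butyl{[(3R,4S)-1-[(4-methoxybenzyl)oxy]-4-methylhex-5-en-3-yl]oxy}dimethylsilane
Conditions: TBSOTf, 2,6-lutidine, CH2Cl2, −78 → 0 °C
Reagents that add atoms: tert-butyldimethylsilyl triflate (CC(C)(C)[Si](C)(C)OS(=O)(=O)C(F)(F)F)
Why: Silylation of a secondary alcohol with a silyl triflate and a hindered base touches no stereocentre.

Step 4
Reactants: 5 tert-butyl{[(3R,4S)-1-[(4-methoxybenzyl)oxy]-4-methylhex-5-en-3-yl]oxy}dimethylsilane
Product: 7 (3S,4R)-4-[(tert-butyldimethylsilyl)oxy]-6-[(4-methoxybenzyl)oxy]-3-methylhexan-1-ol, via B-alkyl-9-borabicyclononane 6 (not isolated)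
Conditions: 9-BBN, THF, 0 °C → rt; then NaOH, H2O2, 0 °C → rt
Reagents that add atoms: hydrogen peroxide (OO)
Why: Anti-Markovnikov hydroboration of the monosubstituted olefin with a bulky borane, then oxidation, should give the C8 primary alcohol without affecting C10.

Step 5
Reactants: 7 (3S,4R)-4-[(tert-butyldimethylsilyl)oxy]-6-[(4-methoxybenzyl)oxy]-3-methylhexan-1-ol
Product: 8 (3S,4R)-4-[(tert-butyldimethylsilyl)oxy]-6-[(4-methoxybenzyl)oxy]-3-methylhexanal
Conditions: Dess–Martin periodinane, NaHCO3, CH2Cl2, 0 °C → rt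
Reagents that add atoms: none
Why: Buffered Dess–Martin oxidation should give the C8 aldehyde, which has no α-stereocentre to lose.

Step 6
Reactants: 9 acrolein; 10 prop-1-ynylmagnesium bromide
Product: 11 rac-hex-1-en-4-yn-3-ol
Conditions: THF, −78 °C; sat. aq NH4Cl
Reagents that add atoms: none
Why: Alkynyl Grignard reagents add 1,2 to enals, which gives the racemic C6 carbinol flanked by vinyl and propynyl groups.

Step 7
Reactants: 11 rac-hex-1-en-4-yn-3-ol
Product: 13 rac-(4Z)-5-iodohexa-1,4-dien-3-ol, via cyclic alkenylalanate 12 (not isolated)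
Conditions: Red-Al, THF, 0 °C → rt; EtOAc; I2, THF, −78 → 0 °C
Reagents that add atoms: iodine (II)
Why: Alkoxide-directed trans-hydroalumination of the propargylic alcohol places aluminium on the distal carbon (C4) in a five-membered alanate, and iodinolysis with retention should give the iodide with iodine cis to C6 (Z); the isolated vinyl group is inert.

Step 8
Reactants: 13 rac-(4Z)-5-iodohexa-1,4-dien-3-ol
Product: 14 (3S,4Z)-5-iodohexa-1,4-dien-3-ol
Conditions: Ti(Oi-Pr)4 (10 mol %), L-(+)-DIPT (15 mol %), t-BuOOH (0.6 equiv), 4 Å MS, CH2Cl2, −20 °C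
Reagents that add atoms: none
Why: Sharpless kinetic resolution: with L-(+)-tartrate the 3R enantiomer should be epoxidised at its vinyl group much faster, so the 3S alcohol is recovered; the Z-configured, iodine-bearing olefin is a poor substrate and should stay intact.

Step 9
Reactants: 14 (3S,4Z)-5-iodohexa-1,4-dien-3-ol; 15 2-(bromomethyl)prop-2-enoic acid
Product: 17 (3S,4Z)-5-iodohexa-1,4-dien-3-yl 2-(bromomethyl)prop-2-enoate, via O-acylisourea 16 (not isolated)
Conditions: DCC, DMAP (5 mol %), CH2Cl2, 0 °C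
Reagents that add atoms: none
Why: Steglich esterification acylates the carbinol oxygen without breaking the C6–O bond, so the configuration is kept; low temperature and little DMAP should spare the allylic bromide.

Step 10
Reactants: 17 (3S,4Z)-5-iodohexa-1,4-dien-3-yl 2-(bromomethyl)prop-2-enoate
Product: 18 (5S)-3-(bromomethyl)-5-[(1Z)-2-iodoprop-1-en-1-yl]furan-2(5H)-one
Conditions: Grubbs II (5 mol %), CH2Cl2 (0.01 M), 40 °C
Reagents that add atoms: none
Why: Ring-closing metathesis between the vinyl group and the 1,1-disubstituted acrylate olefin should close the butenolide (C7=C11) with loss of ethene; the trisubstituted iodoalkene does not engage.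

Step 11
Reactants: 8 (3S,4R)-4-[(tert-butyldimethylsilyl)oxy]-6-[(4-methoxybenzyl)oxy]-3-methylhexanal; 18 (5S)-3-(bromomethyl)-5-[(1Z)-2-iodoprop-1-en-1-yl]furan-2(5H)-one
Product: 20 (1R,6S,7R,8S,10S) C8 carbinol with trans α-methylene lactone, via allylzinc bromide 19 (not isolated)
Conditions: Zn dust, THF/sat. aq NH4Cl, 0 °C → rt
Reagents that add atoms: none
Why: Barbier allylation: zinc inserts only into the allylic C–Br bond and the allylzinc adds through C7 in a chair transition state, anti to the C6 alkenyl group (trans lactone, 7R) and, because C6 is locked trans to CH2Zn, with 7,8-anti topicity, which should give the 8S carbinol and unveil the methylene lactone.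

Step 12
Reactants: 20 (1R,6S,7R,8S,10S) C8 carbinol; 21 tiglic acid
Product: 23 (1R,6S,7R,8R,10S) C8 tiglate with C3 PMB ether, via alkoxyphosphonium tiglate 22 (not isolated)
Conditions: PPh3, DIAD, toluene, 0 °C → rt
Reagents that add atoms: none
Why: Mitsunobu esterification: tiglate displaces the C8 oxyphosphonium group in an SN2 step, which installs the ester and inverts C8 from S to R as the target requires.

Step 13
Reactants: 23 (1R,6S,7R,8R,10S) C8 tiglate with C3 PMB ether
Product: 24 (1R,6S,7R,8R,10S) C3 primary alcohol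
Conditions: DDQ, CH2Cl2/pH 7 buffer, 0 °C
Reagents that add atoms: none
Why: Oxidative PMB cleavage via the benzylic oxocarbenium ion should leave the silyl ether, both esters, the alkenyl iodide and the electron-poor olefins untouched.

Step 14
Reactants: 24 (1R,6S,7R,8R,10S) C3 primary alcohol
Product: 25 (1R,6S,7R,8R,10S) seco aldehyde
Conditions: Dess–Martin periodinane, NaHCO3, CH2Cl2, 0 °C → rt
Reagents that add atoms: none
Why: Buffered Dess–Martin oxidation should give the β-silyloxy aldehyde without elimination; it is used at once.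

Step 15
Reactants: 25 (1R,6S,7R,8R,10S) seco aldehyde
Product: 27 (1R,3R,4Z,6R,7R,8R,10S) 3-hydroxy-4Z-ene macrocycle, via alkenylchromium(III) dichloride 26 (not isolated)
Conditions: CrCl2 (excess), NiCl2 (cat.), degassed DMSO, rt, syringe-pump addition of 25 (final ca. 2 mM)
Reagents that add atoms: none
Why: Nickel(0), formed from NiCl2 and Cr(II), inserts into the C4–I bond with retention of the Z geometry, transmetallation gives alkenylchromium 26, and this adds to the C3 aldehyde. The closest known reaction type is the intramolecular Ni/Cr-mediated alkenyl iodide–aldehyde coupling used for ten-membered and larger carbocycles. The ten-membered ring closes in a 10-exo-trig addition, helped by high dilution and by the two turn elements already present, the trans-fused C6–C7 lactone and the Z olefin. The new stereocentre C3 is set by the ring-forming transition state: with C2 and C7 on the same olefin face and the aldehyde hydrogen, not oxygen, turned towards C6 to avoid 1,3-allylic strain, the 3R carbinol should form. The step needs chemoselectivity, which is secured because the organochromium species adds to aldehydes but not to the tiglate, the lactone or its methylene group, and because 25 holds no other carbon–halogen bond. Selectivity at C3 is needed only as the handle for the epoxidation, since C3 ends as a ketone.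

Step 16
Reactants: 27 (1R,3R,4Z,6R,7R,8R,10S) 3-hydroxy-4Z-ene macrocycle
Product: 28 (1R,3R,4S,5R,6S,7R,8R,10S) epoxy alcohol
Conditions: mCPBA, NaHCO3, CH2Cl2, 0 °C
Reagents that add atoms: 3-chloroperoxybenzoic acid (OOC(=O)c1cccc(Cl)c1)
Why: Hydrogen-bond-directed (Henbest) peracid epoxidation: with C3–H eclipsing the Z olefin, the 3R hydroxyl lies on the face opposite C2 and C7 and should deliver the peracid there (threo), which is the epoxide face of the target; the conjugated methylene-lactone and tiglate olefins are too electron-poor to react.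

Step 17
Reactants: 28 (1R,3R,4S,5R,6S,7R,8R,10S) epoxy alcohol
Product: 29 (1R,4R,5R,6S,7R,8R,10S) epoxy ketone
Conditions: Dess–Martin periodinane, NaHCO3, CH2Cl2, 0 °C → rt
Reagents that add atoms: none
Why: Buffered Dess–Martin oxidation of the epoxy carbinol should give the α,β-epoxy ketone without opening the epoxide; C4 is quaternary and cannot epimerise.

Step 18
Reactants: 29 (1R,4R,5R,6S,7R,8R,10S) epoxy ketone
Product: 30 target
Conditions: HF·pyridine, pyridine, THF, 0 °C → rt
Reagents that add atoms: none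
Why: Buffered fluoride desilylation should free the C1 hydroxyl without the β-elimination or retro-aldol cleavage that basic fluoride could cause in the β-hydroxy ketone.

Compound list
1 | 3-[(4-methoxybenzyl)oxy]propan-1-ol | COc1ccc(COCCCO)cc1 | starting material
2 | 3-[(4-methoxybenzyl)oxy]propanal | COc1ccc(COCCC=O)cc1 | intermediate
3 | (3R,4S)-1-[(4-methoxybenzyl)oxy]-4-methylhex-5-en-3-yl diisopinocampheylborinate | COc1ccc(COCC[C@@H](OB([C@@H]2C[C@@H]3C[C@H]([C@H]2C)C3(C)C)[C@@H]2C[C@@H]3C[C@H]([C@H]2C)C3(C)C)[C@@H](C)C=C)cc1 | intermediate (not isolated)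
4 | (3R,4S)-1-[(4-methoxybenzyl)oxy]-4-methylhex-5-en-3-ol | COc1ccc(COCC[C@@H](O)[C@@H](C)C=C)cc1 | intermediate
5 | tert-butyl{[(3R,4S)-1-[(4-methoxybenzyl)oxy]-4-methylhex-5-en-3-yl]oxy}dimethylsilane | COc1ccc(COCC[C@@H](O[Si](C)(C)C(C)(C)C)[C@@H](C)C=C)cc1 | intermediate
6 | 9-[(3S,4R)-4-[(tert-butyldimethylsilyl)oxy]-6-[(4-methoxybenzyl)oxy]-3-methylhexyl]-9-borabicyclo[3.3.1]nonane | COc1ccc(COCC[C@@H](O[Si](C)(C)C(C)(C)C)[C@@H](C)CCB2C3CCCC2CCC3)cc1 | intermediate (not isolated)
7 | (3S,4R)-4-[(tert-butyldimethylsilyl)oxy]-6-[(4-methoxybenzyl)oxy]-3-methylhexan-1-ol | COc1ccc(COCC[C@@H](O[Si](C)(C)C(C)(C)C)[C@@H](C)CCO)cc1 | intermediate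
8 | (3S,4R)-4-[(tert-butyldimethylsilyl)oxy]-6-[(4-methoxybenzyl)oxy]-3-methylhexanal | COc1ccc(COCC[C@@H](O[Si](C)(C)C(C)(C)C)[C@@H](C)CC=O)cc1 | intermediate
9 | acrolein | C=CC=O | starting material
10 | prop-1-ynylmagnesium bromide | CC#C[Mg]Br | starting material
11 | rac-hex-1-en-4-yn-3-ol | C=CC(O)C#CC | intermediate
12 | sodium 2,2-bis(2-methoxyethoxy)-3-methyl-5-vinyl-2,5-dihydro-1,2-oxaaluminol-2-uide (cyclic Z-alkenylalanate) | C=CC1O[Al-](OCCOC)(OCCOC)C(C)=C1.[Na+] | intermediate (not isolated)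
13 | rac-(4Z)-5-iodohexa-1,4-dien-3-ol | C=CC(O)/C=C(C)\I | intermediate
14 | (3S,4Z)-5-iodohexa-1,4-dien-3-ol | C=C[C@H](O)/C=C(C)\I | intermediate
15 | 2-(bromomethyl)prop-2-enoic acid | C=C(CBr)C(=O)O | starting material
16 | O-[2-(bromomethyl)acryloyl]-N,N'-dicyclohexylisourea | C=C(CBr)C(=O)OC(=NC1CCCCC1)NC1CCCCC1 | intermediate (not isolated)
17 | (3S,4Z)-5-iodohexa-1,4-dien-3-yl 2-(bromomethyl)prop-2-enoate | C=C[C@H](OC(=O)C(=C)CBr)/C=C(C)\I | intermediate
18 | (5S)-3-(bromomethyl)-5-[(1Z)-2-iodoprop-1-en-1-yl]furan-2(5H)-one | BrCC1=C[C@@H](/C=C(C)\I)OC1=O | intermediate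
19 | {[(5S)-5-[(1Z)-2-iodoprop-1-en-1-yl]-2-oxo-2,5-dihydrofuran-3-yl]methyl}zinc bromide | Br[Zn]CC1=C[C@@H](/C=C(C)\I)OC1=O | intermediate (not isolated)
20 | (4R,5S)-4-[(1S,3S,4R)-4-[(tert-butyldimethylsilyl)oxy]-1-hydroxy-6-[(4-methoxybenzyl)oxy]-3-methylhexyl]-5-[(1Z)-2-iodoprop-1-en-1-yl]-3-methylideneoxolan-2-one (germacrane 1R,6S,7R,8S,10S) | COc1ccc(COCC[C@@H](O[Si](C)(C)C(C)(C)C)[C@@H](C)C[C@H](O)[C@@H]2[C@@H](/C=C(C)\I)OC(=O)C2=C)cc1 | intermediate
21 | tiglic acid, (2E)-2-methylbut-2-enoic acid | C/C=C(\C)C(=O)O | starting material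
22 | C8 (triphenylphosphonio)oxy derivative of 20 as its tiglate salt | COc1ccc(COCC[C@@H](O[Si](C)(C)C(C)(C)C)[C@@H](C)C[C@H](O[P+](c2ccccc2)(c2ccccc2)c2ccccc2)[C@@H]2[C@@H](/C=C(C)\I)OC(=O)C2=C)cc1.C/C=C(\C)C(=O)[O-] | intermediate (not isolated)
23 | (1R,3S,4R)-4-[(tert-butyldimethylsilyl)oxy]-1-{(2S,3R)-2-[(1Z)-2-iodoprop-1-en-1-yl]-4-methylidene-5-oxooxolan-3-yl}-6-[(4-methoxybenzyl)oxy]-3-methylhexyl (2E)-2-methylbut-2-enoate (germacrane 1R,6S,7R,8R,10S) | COc1ccc(COCC[C@@H](O[Si](C)(C)C(C)(C)C)[C@@H](C)C[C@@H](OC(=O)/C(C)=C/C)[C@@H]2[C@@H](/C=C(C)\I)OC(=O)C2=C)cc1 | intermediate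
24 | C3 primary alcohol of 23 after PMB removal (germacrane 1R,6S,7R,8R,10S) | OCC[C@@H](O[Si](C)(C)C(C)(C)C)[C@@H](C)C[C@@H](OC(=O)/C(C)=C/C)[C@@H]1[C@@H](/C=C(C)\I)OC(=O)C1=C | intermediate
25 | seco aldehyde: C3 aldehyde, C4 (Z)-alkenyl iodide, trans methylene lactone, C8 tiglate, C1 OTBS (germacrane 1R,6S,7R,8R,10S) | O=CC[C@@H](O[Si](C)(C)C(C)(C)C)[C@@H](C)C[C@@H](OC(=O)/C(C)=C/C)[C@@H]1[C@@H](/C=C(C)\I)OC(=O)C1=C | intermediate
26 | C4 alkenylchromium(III) dichloride derived from 25 | O=CC[C@@H](O[Si](C)(C)C(C)(C)C)[C@@H](C)C[C@@H](OC(=O)/C(C)=C/C)[C@@H]1[C@@H](/C=C(C)\[Cr](Cl)Cl)OC(=O)C1=C | intermediate (not isolated)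
27 | 3-hydroxy-4Z-ene macrocycle (germacrane 1R,3R,4Z,6R,7R,8R,10S; 1-OTBS, 8-tiglate, 6,12-olide) | C1[C@@H](O)/C(C)=C\[C@H]2OC(=O)C(=C)[C@@H]2[C@H](OC(=O)/C(C)=C/C)C[C@H](C)[C@@H]1O[Si](C)(C)C(C)(C)C | intermediate
28 | 4,5-epoxy-3-ol (germacrane 1R,3R,4S,5R,6S,7R,8R,10S; 1-OTBS) | C=C1C(=O)O[C@H]2[C@H]1[C@H](OC(=O)/C(C)=C/C)C[C@H](C)[C@H](O[Si](C)(C)C(C)(C)C)C[C@@H](O)[C@]1(C)O[C@H]21 | intermediate
29 | 4,5-epoxy-3-one (germacrane 1R,4R,5R,6S,7R,8R,10S; 1-OTBS) | C=C1C(=O)O[C@H]2[C@H]1[C@H](OC(=O)/C(C)=C/C)C[C@H](C)[C@H](O[Si](C)(C)C(C)(C)C)CC(=O)[C@]1(C)O[C@H]21 | intermediate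
30 | target (germacrane 1R,4R,5R,6S,7R,8R,10S) | C=C1C(=O)O[C@H]2[C@H]1[C@H](OC(=O)/C(C)=C/C)C[C@H](C)[C@H](O)CC(=O)[C@]1(C)O[C@H]21 | target

Total step count: 18. Longest linear sequence: 13 steps (steps 1–5 or 6–10, then 11–18).

Steps most likely to fail

1. Step 15. The ten-membered closure may be outrun by intermolecular coupling, and the aldehyde may be attacked mainly on its other face, so that the carbinol arrives as the 3S epimer. The fallback sets out from 25 and changes the way oxygen is delivered instead of correcting C3. The closure product is then the 3S carbinol F1. It is epoxidised by vanadium-alkoxide delivery (VO(acac)2, t-BuOOH, CH2Cl2), which in Z and medium-ring allylic alcohols places the epoxide erythro (cis) to the hydroxyl. For the 3S epimer that is the same olefin face as in 28, so the 3S epoxy alcohol F2 should result. Dess–Martin oxidation of F2 erases C3 and comes back to the route at 29.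

2. Step 12. Displacement at the hindered C8 centre by the weakly acidic tiglic acid may be slow, so that elimination towards C7 or acyl transfer with retention competes. The fallback sets out from 20 and separates inversion from acylation. A Mitsunobu reaction with formic acid (PPh3, DIAD, THF) gives the inverted 8R formate F3. Mild methanolysis (KHCO3, MeOH, 0 °C) frees the 8R alcohol F4. Yamaguchi esterification with tiglic acid 21 (2,4,6-trichlorobenzoyl chloride, Et3N; DMAP, toluene), which retains configuration, comes back to the route at 23.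

3. Step 16. Facial selectivity may be poor if the ring does not hold the hydroxyl on the open olefin face, and the peracid may act elsewhere. The fallback sets out from 27 and replaces hydroxyl delivery by substrate-controlled nucleophilic epoxidation. Dess–Martin oxidation gives the (Z)-enone F5. Weitz–Scheffer epoxidation (t-BuOOH, DBU, CH2Cl2, 0 °C) should attack C5 from the face away from C2 and C7 and close onto C4 before the ring-held enolate can rotate. This gives the cis-epoxy ketone directly and comes back to the route at 29, so step 17 is not needed.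

Further compounds
F1 | step 15 | 3S epimer of 27 (germacrane 1R,3S,4Z,6R,7R,8R,10S) | C1[C@H](O)/C(C)=C\[C@H]2OC(=O)C(=C)[C@@H]2[C@H](OC(=O)/C(C)=C/C)C[C@H](C)[C@@H]1O[Si](C)(C)C(C)(C)C
F2 | step 15 | 3S epimer of 28 (germacrane 1R,3S,4S,5R,6S,7R,8R,10S) | C=C1C(=O)O[C@H]2[C@H]1[C@H](OC(=O)/C(C)=C/C)C[C@H](C)[C@H](O[Si](C)(C)C(C)(C)C)C[C@H](O)[C@]1(C)O[C@H]21
F3 | step 12 | 8R formate of the C8 carbinol (germacrane 1R,6S,7R,8R,10S) | COc1ccc(COCC[C@@H](O[Si](C)(C)C(C)(C)C)[C@@H](C)C[C@@H](OC=O)[C@@H]2[C@@H](/C=C(C)\I)OC(=O)C2=C)cc1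
F4 | step 12 | 8R epimer of 20 (germacrane 1R,6S,7R,8R,10S) | COc1ccc(COCC[C@@H](O[Si](C)(C)C(C)(C)C)[C@@H](C)C[C@@H](O)[C@@H]2[C@@H](/C=C(C)\I)OC(=O)C2=C)cc1
F5 | step 16 | (4Z)-3-oxo-4-ene macrocycle (germacrane 1R,4Z,6R,7R,8R,10S) | C1C(=O)/C(C)=C\[C@H]2OC(=O)C(=C)[C@@H]2[C@H](OC(=O)/C(C)=C/C)C[C@H](C)[C@@H]1O[Si](C)(C)C(C)(C)C
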